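**Remarks on the chemistry (assumptions)**

- Positions are numbered as in the cassanes. Ring A is C1–C5 and C10; ring B is C5–C10; ring C is C8, C9, C11, C13, C14; the lactone is C13, C12(=O), O, C16, C15; C17 is the ester carbon on C14; C20 is the methyl on C10. α is the face opposite to C20.
- Mono-tert-butyl fumarate (9), ylide 22 and allyl acetate (26) are taken as purchased.
- The ligand enantiomer in step 20 is assigned by a test reaction on this enolate; the one that furnishes 27 is used.

## Analysis of the target

Spirocaesalmin (40) is a rearranged cassane: a trans-decalin (rings A and B) is trans-fused at C8–C9 to a cyclopentane ring C (C8, C9, C11, C13, C14), and C13 is the spiro atom of a γ-lactone (C13, C12, O, C16, C15) whose C15–C16 bond carries an epoxide, so C16 is an acetal carbon of an acyloxy epoxide. Ten stereocentres are present (C1, C5, C7, C8, C9, C10, C13, C14, C15, C16): 10β-methyl, 5α-OH, 9α-H and 8β-H define the trans-anti-trans core; the 1α-acetate is axial and the 7β-acetate equatorial; the C14 ester is β (cis to H8, trans to C7 on ring C); at C13, C15 is β and the lactone carbonyl C12 is α; the epoxide oxygen lies on the lactone face turned toward C14, next to the C14 ester. The acyloxy epoxide tolerates neither acid, base nor nucleophiles and must come last; the tertiary 5α-OH is β to the C7 oxygen (retro-aldol and dehydration at the ketone stage), and a free 7β-OH can lactonize onto C17. The hard points are three adjacent quaternary carbons (C4, C5, C10), a fourth (C13) flanked by the C14 stereocentre, and an epoxide on the more shielded face of the spiro ring. The route rests on ring A: C4 with its two methyls, C10 with its methyl, the C5–C6 arm and C1 are the skeleton of β-cyclocitral (1), and the 1α-oxygen stands 1,3 to C11, so an ester can tie O1 to C11 and deliver C9 to the α face of C10 while ring B closes.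

## Retrosynthetic reasoning

**Epoxide (40 ⇒ 39 ⇒ 38).** The two C–O bonds of the epoxide are cut last. Direct epoxidation of enol lactone 38 is expected from the C11 side, because the β-ester on C14 covers the other face. The oxygen therefore has to arrive by anti addition: bromine on the open face (39), then closure from the C16 hydroxyl with inversion at C15.

**Spiro lactone (38 ⇒ 36 ⇒ 34 ⇒ 32).** The enol lactone is the dehydrated pseudo-acid 36, a C16 aldehyde held by the C12 acid. Cutting the terminal carbon of an allyl group leads to acid 34 and its tert-butyl ester 32. Allyl and tert-butyl ester on C13 thus stand for C15–C16 and C12, and the two acetates can already be in place (32 ⇒ 31 ⇒ 30).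

**C17 and the C8/C14 stereocentres (30 ⇒ 29 ⇒ 28 ⇒ 27).** The C14–C17 bond is cut back to a ring C ketone through its enol triflate. Forward, carbonylation and conjugate reduction must protonate C8 to the trans B/C fusion and let C14 settle as the β-ester. This avoids olefinating a ketone flanked by a quaternary and a tertiary carbon.

**Quaternary C13 (27 ⇒ 25 + 26).** The C13–C15 bond is cut to a β-keto ester enolate and allyl donor 26. C13 is the only doubly activated carbon; the trans-hydrindanone enolate has almost no facial bias, so a chiral palladium catalyst must choose the β face.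

**Ring C (25 ⇒ 24).** The C13–C14 bond is cut as a Dieckmann condensation. The ester carbon left on C8 by the cycloaddition (C14) is the electrophile and the propanoate arm on C9 the nucleophile, so both carbonyl carbons of the dienophile become ring C atoms (C11 and C14).

**C11–C13 bond and release of the tether (24 ⇒ 23 ⇒ 21 + 22; 21 ⇒ 20 ⇒ 19 ⇒ 18).** The two-carbon arm comes from a Wittig reaction of aldehyde 21 with 22. The aldehyde is reached from lactone 18 through a Weinreb amide, so that O1 is silylated before the aldehyde is freed. Opening to the lactol instead would expose a hydroxy enoate able to close back by oxa-Michael addition.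

**Ring B oxygens (18 ⇒ 17 ⇒ 16 ⇒ 15 ⇒ 14 ⇒ 13).** The 5α-OH/7β-OH pair is traced to the 5-ene and the 7α-silyloxy group of cycloadduct 13 by directed epoxidation, oxidation, reductive epoxide opening and a 5-OH-directed reduction. These steps are run on the rigid lactone and without base, because in 13 the 7α-oxygen is antiperiplanar to H8 and β to the ester.

**Ring B (13 ⇒ 12), the key disconnection.** C9–C10 and C7–C8 are cut in the retro-Diels–Alder sense; the lactone is the former tether. The cut reveals the cyclocitral ring A, accounts for the quaternary C10 and three further stereocentres in one step, and leaves only an ester between the two halves.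

**Precursor (12 ⇒ 11 ⇒ 10 ⇒ 8 + 9; 8 ⇒ 5 + 6; 5 ⇒ 3 ⇒ 2 ⇒ 1).** The silyl dienol ether is the enol form of aldehyde 11; the ester bond to 9 is cut next; C7 comes from phosphonium salt 6. The single stereocentre C1 comes from asymmetric reduction of enone 3, made by allylic oxidation of acetal 2 of aldehyde 1.

## Alternatives that were turned down

**Alternative 1:** The cut is C13–C15. A carbon radical at C15, generated from a bromoacetal on the C17 oxygen, adds 6-exo to C13 of an exocyclic vinyl sulfone, and the sulfonyl-stabilized radical is reduced to give A1.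
- For: radical cyclizations of the Ueno–Stork type are dependable. Because the radical is delivered from the C14 substituent, the new bond must be cis to C17, so C13 is fixed by geometry. On this point it is stronger than the chosen route, where C13 depends on a chiral catalyst.
- Against: in A1 three carbons are at the wrong oxidation level (C12 as a sulfonylmethyl group, C17 as an ether carbon, C16 as a mixed acetal), so several redox steps follow. The radical must attack a fully substituted alkene carbon. The step presupposes the whole tricyclic core with C8, C9, C10 and C14 set.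
- Comparison: the chosen key step is spent on the core (ring B, quaternary C10, four stereocentres) from a ten-carbon terpene aldehyde, and C12/C17 arrive at the carboxyl level through Dieckmann and carbonylation chemistry. What is given up is the built-in control of C13.

**Alternative 2:** The cut is C11–C13 together with C9=C11. A diazomethyl anion reagent turns a C9 ketone into an alkylidene carbene whose carbon (C11) inserts into the tertiary C13–H bond, closing ring C as cyclopentene A2.
- For: 1,5 C–H insertion proceeds with retention, so a C13 stereocentre made earlier is carried into the quaternary centre, and C12 and C15–C16 are already attached. C13 is again better defined than by a catalyst-controlled allylation.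
- Against: the C9 ketone is flanked by the quaternary C10 and the substituted C8. Other 1,5 C–H bonds compete (C1–H activated by oxygen, the C10 methyl), as do the silyl ethers. The acyclic C13 and C14 centres must be built beforehand in a side chain. Afterwards C9=C11 must be hydrogenated from the α face and C12 oxidized from the ether level.
- Comparison: the Diels–Alder route sets C9 directly from the alkene geometry and needs no preformed acyclic stereo-array, at the price of making C13 after the ring.

**Alternative 3:** The cut is C7–C8. An N-heterocyclic carbene turns a C7 aldehyde into an acyl anion equivalent that adds to C8 of a ring C cyclopentene ester, closing ring B as ketone A3.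
- For: A3 already has C7 as the ketone needed for the 5-OH-directed reduction, so no inversion at C7 is required and the ring B oxidation sequence is shorter; here it is stronger than the chosen route. The catalysis is mild.
- Against: the acceptor is a hindered, weakly activated cyclopentene ester next to a quaternary carbon. C8 and C14 are set only by protonation. The β-silyloxy aldehyde can eliminate or fragment under the basic carbene conditions. Above all, the C9–C10 bond between ring C and the quaternary C10 must already exist, so the hardest bond of the core is moved to an earlier, unsolved step.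
- Comparison: the chosen key step forms exactly that C9–C10 bond together with C7–C8, and pays with a detour at C7 (α-silyloxy, ketone, β-alcohol).

Key step: step 8

## Route

Step 1
Reactants: 1 β-cyclocitral (2,6,6-trimethylcyclohex-1-ene-1-carbaldehyde)
Product: 2 β-cyclocitral dimethyl acetal
Conditions: HC(OMe)3, MeOH, p-TsOH (cat.), 23 °C; then Et3N
Reagents that add atoms: trimethyl orthoformate COC(OC)OC
Why: Acid-catalysed acetalization with the orthoformate as water scavenger masks the aldehyde, whose C–H would not survive the chromium oxidant; the tetrasubstituted alkene is the most substituted isomer and should stay in place.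

Step 2
Reactants: 2 β-cyclocitral dimethyl acetal
Product: 3 3-(dimethoxymethyl)-2,4,4-trimethylcyclohex-2-en-1-one
Conditions: CrO3, 3,5-dimethylpyrazole, CH2Cl2, −20 °C
Reagents that add atoms: chromium trioxide O=[Cr](=O)=O
Why: Allylic oxidation with the CrO3–dimethylpyrazole complex should attack the only ring methylene allylic to the alkene (C1 of the target); the vinylic methyl is primary and slower, and the acetal carbon is deactivated.

Step 3
Reactants: 3 3-(dimethoxymethyl)-2,4,4-trimethylcyclohex-2-en-1-one
Product: 5 (S)-3-hydroxy-2,6,6-trimethylcyclohex-1-ene-1-carbaldehyde, via hydroxy acetal 4 (not isolated)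
Conditions: (R)-2-methyl-CBS-oxazaborolidine (10 mol %), BH3·SMe2, THF, −20 °C; then 1 M HCl, THF–H2O, 0 °C
Reagents that add atoms: water O
Why: Corey–Bakshi–Shibata reduction; the fully substituted alkene arm acts as the large group, so the (R)-catalyst should give the (S)-carbinol (the 1α-oxygen of the target); cold dilute acid then hydrolyses the acetal, the γ-hydroxy enal being too electron-poor to ionize.

Step 4
Reactants: 5 (S)-3-hydroxy-2,6,6-trimethylcyclohex-1-ene-1-carbaldehyde; 6 (methoxymethyl)triphenylphosphonium chloride
Product: 8 (S)-3-(2-methoxyvinyl)-2,4,4-trimethylcyclohex-2-en-1-ol (E/Z mixture), via phosphorus ylide 7 (not isolated)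
Conditions: 6, NaN(SiMe3)2 (2.4 equiv), THF, 0 °C; then 5, 0 → 23 °C
Reagents that add atoms: none
Why: Wittig methoxymethylenation of the hindered enal adds C7 as a masked aldehyde (the first equivalent of base only forms the alkoxide); the enol ether geometry is irrelevant because it is hydrolysed in step 6.

Step 5
Reactants: 8 (S)-3-(2-methoxyvinyl)-2,4,4-trimethylcyclohex-2-en-1-ol; 9 mono-tert-butyl fumarate
Product: 10 tert-butyl (S)-3-(2-methoxyvinyl)-2,4,4-trimethylcyclohex-2-en-1-yl fumarate
Conditions: DCC, DMAP (cat.), CH2Cl2, 0 → 23 °C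
Reagents that add atoms: none
Why: Steglich esterification of the secondary allylic alcohol under neutral conditions keeps the enol ether and the (E)-alkene; it installs the dienophile with the future C8, C9, C11 and C14, after the ylide step that a fumarate would not survive.

Step 6
Reactants: 10 tert-butyl (S)-3-(2-methoxyvinyl)-2,4,4-trimethylcyclohex-2-en-1-yl fumarate
Product: 11 tert-butyl (S)-2,4,4-trimethyl-3-(2-oxoethyl)cyclohex-2-en-1-yl fumarate
Conditions: oxalic acid (0.2 equiv), THF–H2O (5:1), 0 °C
Reagents that add atoms: water O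
Why: Mild enol ether hydrolysis (protonation at C6, water addition at C7, loss of methanol) gives the β,γ-unsaturated aldehyde; short, cold and weakly acidic conditions are chosen so that the allylic ester does not ionize and the alkene does not move into conjugation.

Step 7
Reactants: 11 tert-butyl (S)-2,4,4-trimethyl-3-(2-oxoethyl)cyclohex-2-en-1-yl fumarate
Product: 12 tert-butyl (S)-3-[(E)-2-(tert-butyldimethylsilyloxy)vinyl]-2,4,4-trimethylcyclohex-2-en-1-yl fumarate
Conditions: TBSOTf, Et3N, CH2Cl2, −78 → 23 °C
Reagents that add atoms: tert-butyldimethylsilyl trifluoromethanesulfonate CC(C)(C)[Si](C)(C)OS(=O)(=O)C(F)(F)F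
Why: Soft enolization of the doubly activated C6 methylene gives the conjugated silyl dienol ether; under equilibrating conditions the (E)-isomer should prevail because a (Z)-oxygen would clash with the twisted trimethylcyclohexenyl group, and only (E) can reach the s-cis geometry needed next; 12 is used at once, without acidic silica.

Step 8
Reactants: 12 tert-butyl (S)-3-[(E)-2-(tert-butyldimethylsilyloxy)vinyl]-2,4,4-trimethylcyclohex-2-en-1-yl fumarate
Product: 13 cycloadduct (5-ene; 7α-OTBS; 8α-CO2t-Bu; 8β-H; 9α-H; 10β-CH3; C11 closed as γ-lactone onto the 1α-oxygen)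
Conditions: toluene (0.01 M), BHT (cat.), base-washed sealed tube, 120 °C
Reagents that add atoms: none
Why: On heating, the electron-rich (E)-silyloxydiene C10=C5–C6=C7 and the tethered fumarate C9=C8 should combine in a concerted, asynchronous [4+2], forming C9–C10 and C7–C8; the closest known reaction type is the ester-tethered intramolecular Diels–Alder reaction of dienyl fumarates, and tethered cycloadditions of 2-methyl-1-vinylcyclohexene dienes that create the same quaternary carbon. Ring B closes by the cycloaddition itself (cyclohexene with C5=C6), and the γ-lactone C1–O–C11–C9–C10 closes because the three-atom tether on the diene terminus becomes a five-membered ring (type 1 mode). C10: the short tether anchored on the 1α-oxygen can bring C9 only to the α face, so the methyl ends up β. C9 and C8: the (E)-alkene geometry is transferred, so H9 and H8 are trans; with the tether carbonyl exo and the free ester endo, C11 is cis to the C10 methyl (trans-fused lactone, 9α-H) and C14 is equatorial (8β-H). C7: the (E)-enol ether places the silyloxy group cis to the endo ester, that is α and axial; this centre is corrected in steps 11–13. The selectivity needed is the face, which the tether secures absolutely, and the exo-tether mode, which is favoured by the endo preference of the free ester and by crowding of an endo tether carbonyl under ring A (C3, C4). Dilution, a radical inhibitor and acid-free glass are meant to suppress ionization of the doubly allylic ester and polymerization.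

Step 9
Reactants: 13 cycloadduct
Product: 14 7α-hydroxy-5-ene lactone
Conditions: HF·pyridine, pyridine, THF, 0 → 23 °C
Reagents that add atoms: none
Why: Fluoride cleavage under buffered, non-basic conditions frees the axial allylic alcohol; base is avoided because the 7α-oxygen is β to the C8 ester and antiperiplanar to H8 (E1cB).

Step 10
Reactants: 14 7α-hydroxy-5-ene lactone
Product: 15 5α,6α-epoxy-7α-hydroxy lactone
Conditions: VO(acac)2 (5 mol %), t-BuOOH, CH2Cl2, 0 → 23 °C
Reagents that add atoms: tert-butyl hydroperoxide CC(C)(C)OO
Why: Vanadium-catalysed hydroxyl-directed epoxidation of the pseudoaxial allylic alcohol should deliver oxygen syn to 7α-OH, which is also the face away from the C10 methyl; this fixes the C5–O bond α (trans A/B).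

Step 11
Reactants: 15 5α,6α-epoxy-7α-hydroxy lactone
Product: 16 5α,6α-epoxy-7-oxo lactone
Conditions: n-Pr4N[RuO4] (5 mol %), N-methylmorpholine N-oxide, 4 Å MS, CH2Cl2, 23 °C
Reagents that add atoms: none
Why: Ley–Griffith oxidation under neutral conditions gives the α,β-epoxy ketone without opening the epoxide; C8, now between ketone and ester, rests in its stable equatorial-ester form.

Step 12
Reactants: 16 5α,6α-epoxy-7-oxo lactone
Product: 17 5α-hydroxy-7-oxo lactone
Conditions: SmI2 (2.5 equiv), THF–MeOH, −78 °C
Reagents that add atoms: none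
Why: Reductive cleavage of the Cα–O bond of an α,β-epoxy ketone by SmI2 (ketyl formation, then scission at C6) leaves the tertiary 5α-alcohol; low temperature and methanol as proton source are chosen to avoid retro-aldol cleavage and over-reduction.

Step 13
Reactants: 17 5α-hydroxy-7-oxo lactone
Product: 18 5α,7β-dihydroxy lactone
Conditions: Me4NBH(OAc)3, AcOH–MeCN (1:1), −30 → 0 °C
Reagents that add atoms: none
Why: Evans–Saksena directed reduction; the borohydride binds the 5α-oxygen and delivers hydride intramolecularly to the α face of the C7 ketone, giving the 1,3-anti diol with equatorial 7β-OH, which inverts C7 relative to the cycloadduct.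

Step 14
Reactants: 18 5α,7β-dihydroxy lactone
Product: 19 N-methoxy-N-methylamide at C11 with 1α-, 5α- and 7β-OH (C14 tert-butyl ester kept)
Conditions: MeNH(OMe)·HCl, AlMe3, CH2Cl2, 0 → 35 °C
Reagents that add atoms: N,O-dimethylhydroxylamine hydrochloride CNOC.Cl
Why: Weinreb aminolysis of the γ-lactone by the aluminium amide opens the temporary tether and leaves C11 at the acyl level for a controlled reduction; the hindered tert-butyl ester should not react; 19 is silylated at once because γ-hydroxy amides relactonize.

Step 15
Reactants: 19 Weinreb amide triol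
Product: 20 1α,7β-bis(tert-butyldimethylsilyl) ether of 19
Conditions: TBSOTf (2.6 equiv), 2,6-lutidine, CH2Cl2, −78 → 0 °C
Reagents that add atoms: tert-butyldimethylsilyl trifluoromethanesulfonate CC(C)(C)[Si](C)(C)OS(=O)(=O)C(F)(F)F
Why: Silylation of the two secondary alcohols (the tertiary 5-OH between two quaternary carbons is left) blocks relactonization and removes acidic protons before the base steps; the equatorial 7β-silyloxy group is poorly aligned for β-elimination from a C8 enolate.

Step 16
Reactants: 20 bis-silyl Weinreb amide
Product: 21 C11 aldehyde (1α,7β-OTBS; 5α-OH; C14 tert-butyl ester)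
Conditions: i-Bu2AlH (2.5 equiv), CH2Cl2, −78 °C; aqueous Rochelle salt
Reagents that add atoms: none
Why: Weinreb amide reduction stops at the aldehyde through the stable aluminium chelate (one equivalent is consumed by 5-OH); the tert-butyl ester survives at −78 °C; C9, now α to the aldehyde, rests in the natural equatorial arrangement.

Step 17
Reactants: 21 C11 aldehyde; 22 tert-butyl (triphenylphosphoranylidene)acetate
Product: 23 (E)-enoate (C11=C13 with C12 tert-butyl ester)
Conditions: toluene, 90 °C
Reagents that add atoms: none
Why: Wittig reaction with a stabilized ylide adds C13 and C12 under neutral conditions; no free hydroxyl at C1 is present that could add back to the enoate.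

Step 18
Reactants: 23 (E)-enoate
Product: 24 saturated di-tert-butyl diester
Conditions: H2 (1 atm), Pd/C, EtOAc, 23 °C
Reagents that add atoms: none
Why: Hydrogenation of the disubstituted enoate; no other C=C is present at this stage.

Step 19
Reactants: 24 saturated di-tert-butyl diester
Product: 25 ring C β-keto ester (C14 ketone; CO2t-Bu on C13)
Conditions: KN(SiMe3)2 (3 equiv), THF, −78 → 0 °C; then AcOH
Reagents that add atoms: none
Why: Dieckmann condensation; kinetic deprotonation at the unhindered C13 methylene, 5-exo-trig attack on the C14 ester and loss of tert-butoxide; the product is held as its stabilized enolate, which drives the reaction and shields C8, whereas the other mode (C8 enolate onto C12) would need the hindered tertiary enolate and give a non-enolizable product.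

Step 20
Reactants: 25 ring C β-keto ester; 26 allyl acetate
Product: 27 13β-allyl-13α-CO2t-Bu cyclopentanone
Conditions: Pd2(dba)3·CHCl3 (2.5 mol %), DACH-phenyl Trost ligand (7.5 mol %, enantiomer that gives the drawn C13 configuration), 1,1,3,3-tetramethylguanidine, toluene, 0 °C
Reagents that add atoms: none
Why: Palladium-catalysed asymmetric allylic alkylation of a 2-alkoxycarbonyl cyclopentanone; the planar enolate of the trans-hydrindanone has little bias of its own (H9α below, H8β above), so the chiral pocket should decide and place allyl (C15, C16 and one carbon lost later) on the β face and the ester (C12) α.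

Step 21
Reactants: 27 13β-allyl cyclopentanone
Product: 28 C14 enol triflate (C8=C14)
Conditions: KN(SiMe3)2 (2.2 equiv), PhNTf2, THF, −78 °C
Reagents that add atoms: N-phenylbis(trifluoromethanesulfonimide) O=S(=O)(N(c1ccccc1)S(=O)(=O)C(F)(F)F)C(F)(F)F
Why: With C13 quaternary the ketone can enolize only toward C8; the potassium enolate is trapped as the vinyl triflate at low temperature, and the hindered tertiary alkoxide at C5 should not react.

Step 22
Reactants: 28 C14 enol triflate
Product: 29 methyl 8(14)-ene-17-oate (C8=C14–CO2Me)
Conditions: Pd(OAc)2 (10 mol %), PPh3 (20 mol %), CO (1 atm), MeOH, Et3N, DMF, 60 °C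
Reagents that add atoms: carbon monoxide [C-]#[O+]; methanol CO
Why: Methoxycarbonylation of a vinyl triflate (oxidative addition to zerovalent palladium, CO insertion, methanolysis) installs C17 on C14; the reaction type is established for hindered ring enol triflates next to a quaternary carbon.

Step 23
Reactants: 29 unsaturated methyl ester
Product: 30 saturated ester (8β-H; 14β-CO2Me; 13β-allyl; 13α-CO2t-Bu; 1α,7β-OTBS; 5α-OH)
Conditions: Mg turnings, MeOH, 23 °C
Reagents that add atoms: none
Why: Conjugate reduction by magnesium in methanol (electron transfer, protonation at the β-carbon C8, second electron, protonation at C14); C8 should be protonated axially from the β face to give the trans B/C fusion, since the cis product would put C14 axial and syn to the C10 methyl, and C14 equilibrates through the magnesium enolate to the β-ester, trans to C7 on ring C.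

Step 24
Reactants: 30 saturated ester
Product: 31 1α,7β-diol
Conditions: HF·pyridine, THF, 0 → 40 °C
Reagents that add atoms: none
Why: Fluoride removes both silyl ethers under weakly acidic conditions, which avoid base-induced lactonization of 7β-OH onto the C17 ester; 31 is acetylated without delay.

Step 25
Reactants: 31 1α,7β-diol
Product: 32 1α,7β-diacetate
Conditions: Ac2O, DMAP (cat.), pyridine, 23 °C
Reagents that add atoms: acetic anhydride CC(=O)OC(C)=O
Why: DMAP-catalysed acetylation of the two secondary alcohols; the tertiary 5α-OH between two quaternary carbons should not react.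

Step 26
Reactants: 32 1α,7β-diacetate
Product: 34 C12 carboxylic acid (13β-allyl; diacetate), via bis(trimethylsilyl) derivative 33 (not isolated)
Conditions: TMSOTf, 2,6-lutidine, CH2Cl2, 0 °C; then aqueous citric acid, THF, 23 °C
Reagents that add atoms: none
Why: Silyl triflate with lutidine cleaves the tert-butyl ester by loss of isobutene without protic acid, which spares the tertiary 5-OH from ionization; the silyl ester and the 5-O-silyl ether fall off on mild aqueous acid work-up.

Step 27
Reactants: 34 C12 carboxylic acid
Product: 36 spiro γ-lactol (pseudo-acid; 16-OH), via ozonide 35 (not isolated)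
Conditions: O3, CH2Cl2, −78 °C; then PPh3, −78 → 23 °C
Reagents that add atoms: ozone [O-][O+]=O
Why: Ozonolysis of the terminal alkene, the only C=C, gives the C16 aldehyde, which the neighbouring C12 acid captures as the five-membered lactol; the quaternary C13 favours the ring form.

Step 28
Reactants: 36 spiro γ-lactol
Product: 38 spiro enol lactone (C15=C16), via lactol mesylate 37 (not isolated)
Conditions: MsCl, Et3N, CH2Cl2, −20 → 23 °C
Reagents that add atoms: none
Why: Mesylation of the lactol hydroxyl and amine-promoted elimination through the acyloxy-stabilized cation (loss of H15) give the enol lactone; the double bond cannot move into conjugation because C13 is quaternary.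

Step 29
Reactants: 38 spiro enol lactone
Product: 39 15-bromo-16-hydroxy spiro lactone (Br on the face turned toward C11)
Conditions: NBS, THF–H2O (4:1), 0 °C
Reagents that add atoms: N-bromosuccinimide O=C1CCC(=O)N1Br; water O
Why: Bromohydrin formation of an enol ester; bromine should add to the nucleophilic C15 from the open face of the spiro ring (the C11 side, since the C14 ester shields the other side) and water to the acyloxy-stabilized C16 cation; the C16 epimers interconvert by ring–chain tautomerism.

Step 30
Reactants: 39 bromo lactol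
Product: 40 spirocaesalmin
Conditions: Ag2O, 4 Å MS, CH2Cl2, 23 °C, dark
Reagents that add atoms: none
Why: Proposed new method: the lactol hydroxyl of a pseudo-acid serves as the internal nucleophile of a silver-assisted halohydrin closure; the anomer with OH anti to bromine attacks C15 from the back, so the oxygen ends on the face turned toward C14, opposite to the face bromine took (direct epoxidation of 38 would take the open C11 face and give the epimeric epoxide); neutral silver oxide avoids a free lactol alkoxide, which would open to the carboxylate; the closest known reactions are the Ag2O closure of trans-bromohydrins and the formation of 1,2-anhydro sugars from lactols that carry a leaving group on C2.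

## Compound list

1 | β-cyclocitral (2,6,6-trimethylcyclohex-1-ene-1-carbaldehyde) | CC1=C(C=O)C(C)(C)CCC1 | starting material
2 | β-cyclocitral dimethyl acetal (2-(dimethoxymethyl)-1,3,3-trimethylcyclohex-1-ene) | COC(OC)C1=C(C)CCCC1(C)C | intermediate
3 | 3-(dimethoxymethyl)-2,4,4-trimethylcyclohex-2-en-1-one | COC(OC)C1=C(C)C(=O)CCC1(C)C | intermediate
4 | (S)-3-(dimethoxymethyl)-2,4,4-trimethylcyclohex-2-en-1-ol | COC(OC)C1=C(C)[C@@H](O)CCC1(C)C | intermediate (not isolated)
5 | (S)-3-hydroxy-2,6,6-trimethylcyclohex-1-ene-1-carbaldehyde | O=CC1=C(C)[C@@H](O)CCC1(C)C | intermediate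
6 | (methoxymethyl)triphenylphosphonium chloride | COC[P+](c1ccccc1)(c1ccccc1)c1ccccc1.[Cl-] | starting material
7 | (methoxymethylene)triphenylphosphorane | COC=P(c1ccccc1)(c1ccccc1)c1ccccc1 | intermediate (not isolated)
8 | (S)-3-(2-methoxyvinyl)-2,4,4-trimethylcyclohex-2-en-1-ol (E/Z mixture at the enol ether) | COC=CC1=C(C)[C@@H](O)CCC1(C)C | intermediate
9 | mono-tert-butyl fumarate ((E)-4-tert-butoxy-4-oxobut-2-enoic acid) | OC(=O)/C=C/C(=O)OC(C)(C)C | starting material
10 | tert-butyl (S)-3-(2-methoxyvinyl)-2,4,4-trimethylcyclohex-2-en-1-yl fumarate | COC=CC1=C(C)[C@@H](OC(=O)/C=C/C(=O)OC(C)(C)C)CCC1(C)C | intermediate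
11 | tert-butyl (S)-2,4,4-trimethyl-3-(2-oxoethyl)cyclohex-2-en-1-yl fumarate | O=CCC1=C(C)[C@@H](OC(=O)/C=C/C(=O)OC(C)(C)C)CCC1(C)C | intermediate
12 | tert-butyl (S)-3-[(E)-2-(tert-butyldimethylsilyloxy)vinyl]-2,4,4-trimethylcyclohex-2-en-1-yl fumarate (cycloaddition precursor) | CC1=C(/C=C/O[Si](C)(C)C(C)(C)C)C(C)(C)CC[C@@H]1OC(=O)/C=C/C(=O)OC(C)(C)C | intermediate
13 | cycloadduct: rings A/B with 5-ene, 7α-OTBS, 8α-CO2t-Bu (8β-H), 9α-H, 10β-CH3; C11 carbonyl on C9 closed as γ-lactone onto the 1α-oxygen | CC(C)(C)OC(=O)[C@@H]1[C@H](O[Si](C)(C)C(C)(C)C)C=C2C(C)(C)CC[C@@H]3OC(=O)[C@@H]1[C@]23C | intermediate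
14 | 7α-hydroxy-5-ene lactone (13 without the silyl group) | CC(C)(C)OC(=O)[C@@H]1[C@H](O)C=C2C(C)(C)CC[C@@H]3OC(=O)[C@@H]1[C@]23C | intermediate
15 | 5α,6α-epoxy-7α-hydroxy lactone | CC(C)(C)OC(=O)[C@@H]1[C@H](O)[C@@H]2O[C@@]23C(C)(C)CC[C@@H]4OC(=O)[C@@H]1[C@]34C | intermediate
16 | 5α,6α-epoxy-7-oxo lactone | CC(C)(C)OC(=O)[C@@H]1C(=O)[C@@H]2O[C@@]23C(C)(C)CC[C@@H]4OC(=O)[C@@H]1[C@]34C | intermediate
17 | 5α-hydroxy-7-oxo lactone | CC(C)(C)OC(=O)[C@@H]1C(=O)C[C@@]2(O)C(C)(C)CC[C@@H]3OC(=O)[C@@H]1[C@]23C | intermediate
18 | 5α,7β-dihydroxy lactone | CC(C)(C)OC(=O)[C@@H]1[C@@H](O)C[C@@]2(O)C(C)(C)CC[C@@H]3OC(=O)[C@@H]1[C@]23C | intermediate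
19 | ring-opened C11 N-methoxy-N-methylamide with 1α-, 5α-, 7β-OH and tert-butyl ester (C14) on C8 | CC(C)(C)OC(=O)[C@@H]1[C@@H](O)C[C@@]2(O)C(C)(C)CC[C@H](O)[C@]2(C)[C@H]1C(=O)N(C)OC | intermediate
20 | 1α,7β-bis(tert-butyldimethylsilyl) ether of 19 | CC(C)(C)OC(=O)[C@@H]1[C@@H](O[Si](C)(C)C(C)(C)C)C[C@@]2(O)C(C)(C)CC[C@H](O[Si](C)(C)C(C)(C)C)[C@]2(C)[C@H]1C(=O)N(C)OC | intermediate
21 | C11 aldehyde (formyl on C9, 9α-H) with 1α,7β-OTBS, 5α-OH and C14 tert-butyl ester | CC(C)(C)OC(=O)[C@@H]1[C@@H](O[Si](C)(C)C(C)(C)C)C[C@@]2(O)C(C)(C)CC[C@H](O[Si](C)(C)C(C)(C)C)[C@]2(C)[C@H]1C=O | intermediate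
22 | tert-butyl (triphenylphosphoranylidene)acetate | CC(C)(C)OC(=O)C=P(c1ccccc1)(c1ccccc1)c1ccccc1 | starting material
23 | (E)-enoate: C9–CH=CH–CO2t-Bu (C11=C13, C12 ester), C14 tert-butyl ester on C8 | CC(C)(C)OC(=O)[C@@H]1[C@@H](O[Si](C)(C)C(C)(C)C)C[C@@]2(O)C(C)(C)CC[C@H](O[Si](C)(C)C(C)(C)C)[C@]2(C)[C@H]1/C=C/C(=O)OC(C)(C)C | intermediate
24 | saturated di-tert-butyl diester (C9–CH2CH2CO2t-Bu; C8–CO2t-Bu) | CC(C)(C)OC(=O)[C@@H]1[C@@H](O[Si](C)(C)C(C)(C)C)C[C@@]2(O)C(C)(C)CC[C@H](O[Si](C)(C)C(C)(C)C)[C@]2(C)[C@H]1CCC(=O)OC(C)(C)C | intermediate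
25 | ring C β-keto ester: trans-fused cyclopentanone (C14=O) with CO2t-Bu on C13 (C13 epimers and enol) | O=C1[C@@H]2[C@@H](O[Si](C)(C)C(C)(C)C)C[C@@]3(O)C(C)(C)CC[C@H](O[Si](C)(C)C(C)(C)C)[C@]3(C)[C@H]2CC1C(=O)OC(C)(C)C | intermediate
26 | allyl acetate | CC(=O)OCC=C | starting material
27 | 13β-allyl-13α-CO2t-Bu cyclopentanone (C14=O) | O=C1[C@@H]2[C@@H](O[Si](C)(C)C(C)(C)C)C[C@@]3(O)C(C)(C)CC[C@H](O[Si](C)(C)C(C)(C)C)[C@]3(C)[C@H]2C[C@]1(CC=C)C(=O)OC(C)(C)C | intermediate
28 | C14 enol triflate (C8=C14) | O=S(=O)(OC1=C2[C@@H](O[Si](C)(C)C(C)(C)C)C[C@@]3(O)C(C)(C)CC[C@H](O[Si](C)(C)C(C)(C)C)[C@]3(C)[C@H]2C[C@]1(CC=C)C(=O)OC(C)(C)C)C(F)(F)F | intermediate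
29 | methyl 8(14)-ene-17-oate (C8=C14–CO2Me) | COC(=O)C1=C2[C@@H](O[Si](C)(C)C(C)(C)C)C[C@@]3(O)C(C)(C)CC[C@H](O[Si](C)(C)C(C)(C)C)[C@]3(C)[C@H]2C[C@]1(CC=C)C(=O)OC(C)(C)C | intermediate
30 | saturated ester: 8β-H, 14α-H (14β-CO2Me), 13β-allyl, 13α-CO2t-Bu, 1α,7β-OTBS, 5α-OH | COC(=O)[C@H]1[C@@H]2[C@@H](O[Si](C)(C)C(C)(C)C)C[C@@]3(O)C(C)(C)CC[C@H](O[Si](C)(C)C(C)(C)C)[C@]3(C)[C@H]2C[C@]1(CC=C)C(=O)OC(C)(C)C | intermediate
31 | 1α,7β-diol of 30 | COC(=O)[C@H]1[C@@H]2[C@@H](O)C[C@@]3(O)C(C)(C)CC[C@H](O)[C@]3(C)[C@H]2C[C@]1(CC=C)C(=O)OC(C)(C)C | intermediate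
32 | 1α,7β-diacetate (5α-OH free; 13β-allyl; C12 tert-butyl ester) | COC(=O)[C@H]1[C@@H]2[C@@H](OC(C)=O)C[C@@]3(O)C(C)(C)CC[C@H](OC(C)=O)[C@]3(C)[C@H]2C[C@]1(CC=C)C(=O)OC(C)(C)C | intermediate
33 | trimethylsilyl ester and 5-O-trimethylsilyl ether of 34 | COC(=O)[C@H]1[C@@H]2[C@@H](OC(C)=O)C[C@@]3(O[Si](C)(C)C)C(C)(C)CC[C@H](OC(C)=O)[C@]3(C)[C@H]2C[C@]1(CC=C)C(=O)O[Si](C)(C)C | intermediate (not isolated)
34 | C12 carboxylic acid (13β-allyl; diacetate) | COC(=O)[C@H]1[C@@H]2[C@@H](OC(C)=O)C[C@@]3(O)C(C)(C)CC[C@H](OC(C)=O)[C@]3(C)[C@H]2C[C@]1(CC=C)C(=O)O | intermediate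
35 | 1,2,4-trioxolane formed from the allyl group of 34 | COC(=O)[C@H]1[C@@H]2[C@@H](OC(C)=O)C[C@@]3(O)C(C)(C)CC[C@H](OC(C)=O)[C@]3(C)[C@H]2C[C@]1(CC4OOCO4)C(=O)O | intermediate (not isolated)
36 | spiro γ-lactol (pseudo-acid): C13-spiro lactone C12(=O)–O–C16H(OH)–C15H2, C16 epimers | COC(=O)[C@H]1[C@@H]2[C@@H](OC(C)=O)C[C@@]3(O)C(C)(C)CC[C@H](OC(C)=O)[C@]3(C)[C@H]2C[C@]12C(=O)OC(O)C2 | intermediate
37 | 16-O-mesylate of 36 | COC(=O)[C@H]1[C@@H]2[C@@H](OC(C)=O)C[C@@]3(O)C(C)(C)CC[C@H](OC(C)=O)[C@]3(C)[C@H]2C[C@]12C(=O)OC(OS(C)(=O)=O)C2 | intermediate (not isolated)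
38 | spiro enol lactone (C15=C16) | COC(=O)[C@H]1[C@@H]2[C@@H](OC(C)=O)C[C@@]3(O)C(C)(C)CC[C@H](OC(C)=O)[C@]3(C)[C@H]2C[C@]12C(=O)OC=C2 | intermediate
39 | 15-bromo-16-hydroxy spiro lactone (Br on the lactone face turned toward C11; C16 epimers) | COC(=O)[C@H]1[C@@H]2[C@@H](OC(C)=O)C[C@@]3(O)C(C)(C)CC[C@H](OC(C)=O)[C@]3(C)[C@H]2C[C@]12C(=O)OC(O)[C@H]2Br | intermediate
40 | spirocaesalmin | COC(=O)[C@H]1[C@@H]2[C@@H](OC(C)=O)C[C@@]3(O)C(C)(C)CC[C@H](OC(C)=O)[C@]3(C)[C@H]2C[C@]12C(=O)O[C@@H]1O[C@@H]12 | target

## Step count and least certain steps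

Total step count: 30. Longest linear sequence: 30 steps (1 → 40); 6, 9, 22 and 26 are purchased and enter directly.

**Step 30 (bears the label; the least certain step).** Two processes may divert it. The C17 ester carbonyl sits on the same face as the attacking hydroxyl and may take part in the silver-assisted loss of bromide (translactonization). Alternatively, ring–chain opening of the lactol to the β-bromo carboxylate may be followed by β-lactone formation or decarboxylative fragmentation. The fallback uses known reactions, sets out from 38 and returns at 40. Dioxirane epoxidation of 38 in acetone–methanol takes the open C11 face, and the acyloxy epoxide is methanolysed in the flask to the 15-hydroxy-16-methoxy lactone F1. Dess–Martin oxidation gives the 15-ketone F2. NaBH4 at −78 °C attacks from the same open face and gives the epimeric alcohol F3, whose oxygen now lies on the C14 face. TMSBr converts the methyl acetal into the anomeric bromide and silylates O15, giving bromide F4. CsF frees the C15 alkoxide, which displaces the anomeric bromide as in the formation of 1,2-anhydro sugars from 2-hydroxy glycosyl halides, giving 40. F3 must be handled quickly, since a free 15-OH can lactonize onto C17.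

**Step 8 (key step).** Most likely to fail through heterolysis of the C1–O bond, which the silyloxydiene assists (vinylogous elimination), through a [1,5]-hydrogen shift from the C10 methyl at the temperature the twisted diene needs, or through leakage into the endo-tether mode (cis-fused lactone). The last is the least serious: C8 can be equilibrated at the β-keto ester stage (16, 17) and C9 at aldehyde 21, both toward the natural equatorial arrangement. The fallback sets out from 5 and returns at 16; it leaves the C7 oxygen out of the diene. Wittig methylenation of 5 gives dienol F5. Esterification with 9 gives fumarate F6, whose allylic ester is no longer activated by a donor. Cycloaddition at 150–170 °C gives adduct F7. Allylic oxidation (CrO3, 3,5-dimethylpyrazole) at C7, the only allylic methylene, gives enone F8. Nucleophilic epoxidation (t-BuOOH, DBU) from the α face gives epoxy ketone 16.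

**Step 20.** Facial discrimination at C13 may be insufficient if the catalyst works against a small substrate preference, and O-allylation may compete. The fallback runs from 25 to 27 without new compounds: alkylation with allyl bromide under chiral phase-transfer catalysis (N-spiro binaphthyl quaternary ammonium bromide, CsOH·H2O, toluene, −40 °C), where a chiral ion pair replaces the π-allyl palladium complex as the source of induction.

**Step 23.** The 7-silyloxy group may be lost by β-elimination from the carbanion that develops at C8 during electron transfer, or C8 may be protonated from the α face (cis B/C fusion). The fallback sets out from 27 and returns at 30; it adds C17 without touching C8. Methoxymethylenation of ketone 27 (Ph3P=CHOMe) gives enol ether F9. Mild acid hydrolysis gives aldehyde F10, whose C14 can equilibrate to the β-formyl epimer. NaClO2 oxidation gives acid F11, and TMSCHN2 gives 30.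

## Further compounds

F1 | step 30 | 15-hydroxy-16-methoxy spiro lactone (15-OH on the C11 face) | COC(=O)[C@H]1[C@@H]2[C@@H](OC(C)=O)C[C@@]3(O)C(C)(C)CC[C@H](OC(C)=O)[C@]3(C)[C@H]2C[C@]12C(=O)OC(OC)[C@H]2O
F2 | step 30 | 15-oxo-16-methoxy spiro lactone | COC(=O)[C@H]1[C@@H]2[C@@H](OC(C)=O)C[C@@]3(O)C(C)(C)CC[C@H](OC(C)=O)[C@]3(C)[C@H]2C[C@]12C(=O)OC(OC)C2=O
F3 | step 30 | 15-epi-hydroxy-16-methoxy spiro lactone (15-OH on the C14 face) | COC(=O)[C@H]1[C@@H]2[C@@H](OC(C)=O)C[C@@]3(O)C(C)(C)CC[C@H](OC(C)=O)[C@]3(C)[C@H]2C[C@]12C(=O)OC(OC)[C@@H]2O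
F4 | step 30 | 16-bromo-15-(trimethylsilyloxy) spiro lactone | COC(=O)[C@H]1[C@@H]2[C@@H](OC(C)=O)C[C@@]3(O)C(C)(C)CC[C@H](OC(C)=O)[C@]3(C)[C@H]2C[C@]12C(=O)OC(Br)[C@@H]2O[Si](C)(C)C
F5 | step 8 | (S)-2,4,4-trimethyl-3-vinylcyclohex-2-en-1-ol | C=CC1=C(C)[C@@H](O)CCC1(C)C
F6 | step 8 | tert-butyl (S)-2,4,4-trimethyl-3-vinylcyclohex-2-en-1-yl fumarate | C=CC1=C(C)[C@@H](OC(=O)/C=C/C(=O)OC(C)(C)C)CCC1(C)C
F7 | step 8 | cycloadduct without oxygen at C7 (5-ene; 8α-CO2t-Bu; 9α-H; 10β-CH3; 11→1α lactone) | CC(C)(C)OC(=O)[C@@H]1CC=C2C(C)(C)CC[C@@H]3OC(=O)[C@@H]1[C@]23C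
F8 | step 8 | 5-en-7-one lactone | CC(C)(C)OC(=O)[C@@H]1C(=O)C=C2C(C)(C)CC[C@@H]3OC(=O)[C@@H]1[C@]23C
F0 | step 20 | none | none
F9 | step 23 | C14 methoxymethylene compound (enol ether of the C17 aldehyde) | COC=C1[C@@H]2[C@@H](O[Si](C)(C)C(C)(C)C)C[C@@]3(O)C(C)(C)CC[C@H](O[Si](C)(C)C(C)(C)C)[C@]3(C)[C@H]2C[C@]1(CC=C)C(=O)OC(C)(C)C
F10 | step 23 | C17 aldehyde (14β-formyl; 8β-H) | O=C[C@H]1[C@@H]2[C@@H](O[Si](C)(C)C(C)(C)C)C[C@@]3(O)C(C)(C)CC[C@H](O[Si](C)(C)C(C)(C)C)[C@]3(C)[C@H]2C[C@]1(CC=C)C(=O)OC(C)(C)C
F11 | step 23 | C17 carboxylic acid | OC(=O)[C@H]1[C@@H]2[C@@H](O[Si](C)(C)C(C)(C)C)C[C@@]3(O)C(C)(C)CC[C@H](O[Si](C)(C)C(C)(C)C)[C@]3(C)[C@H]2C[C@]1(CC=C)C(=O)OC(C)(C)C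
A1 | alternative 1 | cis-fused 2-ethoxytetrahydropyran acetal with quaternary C13 bearing a phenylsulfonylmethyl group (product of the radical cyclization) | CCO[C@H]1OC[C@H]2[C@@H]3[C@@H](O[Si](C)(C)C(C)(C)C)C[C@@]4(O)C(C)(C)CC[C@H](O[Si](C)(C)C(C)(C)C)[C@]4(C)[C@H]3C[C@]2(C1)CS(=O)(=O)c1ccccc1
A2 | alternative 2 | tricyclic C9=C11 cyclopentene with quaternary C13 (product of the carbene insertion) | COC(=O)[C@H]1[C@@H]2[C@@H](O[Si](C)(C)C(C)(C)C)C[C@@]3(O[Si](CC)(CC)CC)C(C)(C)CC[C@H](O[Si](C)(C)C(C)(C)C)[C@]3(C)C2=C[C@@]1(COCc4ccc(OC)cc4)CC(OC)OC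
A3 | alternative 3 | tricyclic C7 ketone with C8 and C14 set (product of the Stetter reaction) | COC(=O)[C@H]1[C@@H]2C(=O)C[C@@]3(O[Si](CC)(CC)CC)C(C)(C)CC[C@H](O[Si](C)(C)C(C)(C)C)[C@]3(C)[C@H]2C[C@]1(CC(OC)OC)C(=O)OC(C)(C)C
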